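**Retrosynthetic overview**
- 2-Phenylethyl icosanoate ⇒ cut C9–C10 of the icosanoyl chain. Both carbons become carboxyl-bearing CH2 groups (like polarity), giving lauric acid (C11 + CO2) and sebacic acid mono(2-phenylethyl) ester (C9 + CO2). Forward, they are joined by mixed Kolbe anodic decarboxylative radical coupling.
- Enabling feature: C9 and C10 are two unsubstituted methylenes inside the unbranched chain C2–C20, so each can come from a primary, unstabilised alkyl radical that couples instead of being oxidised further. The ester carbon C1 is seven CH2 groups (C2–C8) away from C9, and the phenyl ring sits on the alcohol part, not conjugated with any reacting centre.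
- Half-ester ⇒ mono-tert-butyl sebacate + 2-phenylethanol (Steglich esterification, then acidolysis of the tert-butyl ester).
- No ring is formed; the only ring, the phenyl ring, is bought in 2-phenylethanol.

Key step: step 3

Remark: mono-tert-butyl sebacate, 2-phenylethanol and lauric acid are taken as commercial; the target is achiral, so no stereocentre has to be set.

**Step 1**
Reactants: 1 10-tert-butoxy-10-oxodecanoic acid (mono-tert-butyl sebacate); 2 2-phenylethanol
Product: 3 1-tert-butyl 10-(2-phenylethyl) decanedioate
Conditions: DCC (1.1 equiv), DMAP (0.1 equiv), CH2Cl2, 0 °C → rt
Reagents that add atoms: none
Why: Steglich esterification: DCC turns the free carboxyl of 1 into the O-acylisourea, DMAP relays the acyl group to the primary alcohol 2, and the tert-butyl ester is inert to these neutral conditions.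

**Step 2**
Reactants: 3 1-tert-butyl 10-(2-phenylethyl) decanedioate
Product: 4 10-oxo-10-(2-phenylethoxy)decanoic acid (sebacic acid mono(2-phenylethyl) ester)
Conditions: TFA/CH2Cl2 (1:3), rt; evaporation with toluene
Reagents that add atoms: none
Why: Acid-catalysed AAL1 cleavage of the tert-butyl ester (loss of the tert-butyl cation as isobutene) frees the carboxyl group, while the primary 2-phenylethyl ester cannot ionise and should stay intact.

**Step 3**
Reactants: 4 10-oxo-10-(2-phenylethoxy)decanoic acid; 5 dodecanoic acid (lauric acid, 5 equiv)
Product: 8 2-phenylethyl icosanoate, via undecyl radical 6 (not isolated), via 9-oxo-9-(2-phenylethoxy)nonyl radical 7 (not isolated)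
Conditions: undivided cell, smooth Pt anode/Pt cathode, KOH (ca. 5 mol% of total CO2H, added to the acids), MeOH, 45–50 °C, constant current ca. 0.2 A cm−2, stopped while the bulk is still weakly acidic; silica gel chromatography
Reagents that add atoms: none
Why: Partial neutralisation gives the carboxylates of 4 and 5, which are oxidised by one electron each at the platinum anode at high current density and lose CO2 to give the primary radicals 7 and 6 side by side in the anode layer, where their recombination forms the C9–C10 bond of the icosanoyl chain, while the cathode discharges the carboxyl protons as H2 and so regenerates the base. The closest known reaction type is the mixed (crossed) Kolbe electrolysis of a fatty acid with a half-ester of an α,ω-alkanedioic acid, a classical chain extension of fatty acids. No ring is closed and no stereocentre is formed. The selectivity needed is cross- over homo-coupling and radical coupling over further oxidation to cations: the first is secured statistically by the five-fold excess of cheap 5, so that 7 should meet mostly 6, and the two symmetrical by-products (docosane without an ester group, the C18 diester with two) differ from 8 in polarity and should separate on silica; the second is secured by the substrate, since both radicals are primary, unbranched and carry no α-heteroatom or α-aryl group. The ester (C1, seven methylenes away from the radical carbon) and the non-conjugated phenyl ring should be spectators at the carboxylate-covered anode, and stopping while free acid remains keeps methoxide, and with it ester exchange with the solvent, out of the bulk.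

**Compound list**
1 | 10-tert-butoxy-10-oxodecanoic acid (mono-tert-butyl sebacate) | CC(C)(C)OC(=O)CCCCCCCCC(=O)O | starting material
2 | 2-phenylethanol | OCCc1ccccc1 | starting material
3 | 1-tert-butyl 10-(2-phenylethyl) decanedioate | CC(C)(C)OC(=O)CCCCCCCCC(=O)OCCc1ccccc1 | intermediate
4 | 10-oxo-10-(2-phenylethoxy)decanoic acid | OC(=O)CCCCCCCCC(=O)OCCc1ccccc1 | intermediate
5 | dodecanoic acid (lauric acid) | CCCCCCCCCCCC(=O)O | starting material
6 | undecyl radical | [CH2]CCCCCCCCCC | intermediate
7 | 9-oxo-9-(2-phenylethoxy)nonyl radical | [CH2]CCCCCCCC(=O)OCCc1ccccc1 | intermediate
8 | 2-phenylethyl icosanoate (phenethyl icosanoate) | CCCCCCCCCCCCCCCCCCCC(=O)OCCc1ccccc1 | target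

**Total step count:** 3
**Longest linear sequence:** 3 steps (1 → 3 → 4 → 8)

**Steps most likely to fail**

Step 3: the cross-coupling may lose out to statistical homocoupling, to fouling of the anode by the waxy products, to further oxidation of the radicals (cation-derived ethers and alkenes), or to ester exchange with methanol if the bulk turns alkaline. The fallback replaces the radical union by a polar, copper-catalysed alkyl–alkyl coupling that forms the same C9–C10 bond. It sets out from 2: acid-catalysed esterification with commercial 9-bromononanoic acid (TsOH cat., toluene, Dean–Stark) should give 2-phenylethyl 9-bromononanoate F1. Coupling of F1 with commercial undecylmagnesium bromide (Li2CuCl4 cat., THF/NMP, −10 → 0 °C; Kochi-type substitution at the primary bromide, which should outrun addition to the ester at this temperature) should deliver 8, where the route is rejoined.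

Step 2: the tert-butyl cation may alkylate the phenyl ring (Friedel–Crafts tert-butylation) instead of losing a proton, or the cleavage may stop short. The fallback changes the protecting-group logic from acidolysis to hydrogenolysis. It sets out from 2: Steglich esterification (DCC, DMAP, CH2Cl2) with commercial 10-(benzyloxy)-10-oxodecanoic acid should give benzyl 2-phenylethyl decanedioate F2. Hydrogenolysis (H2, 1 atm, Pd/C, EtOAc, rt) should remove only the benzyl group, because the C–O bond of the 2-phenylethyl ester is not benzylic, and comes back to the route at 4.

Step 1: the O-acylisourea may rearrange to the unreactive N-acylurea before the acyl group is passed on to the alcohol. The fallback forms the ester by O-alkylation of the carboxylate instead of acyl activation. It sets out from 1, which with (2-bromoethyl)benzene and K2CO3 in DMF at 40 °C should give 3 directly (SN2 at the primary bromide by the weakly basic carboxylate, which should not cause elimination to styrene), where the route is rejoined.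

**Further compounds**
F1 | step 3 | 2-phenylethyl 9-bromononanoate | BrCCCCCCCCC(=O)OCCc1ccccc1
F2 | step 2 | benzyl 2-phenylethyl decanedioate | O=C(CCCCCCCCC(=O)OCCc1ccccc1)OCc1ccccc1
F0 | step 1 | none | none
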